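**Plan**

- Retrosynthesis: the C4 ketone is traced back to a C3=C4 alkene; that alkene is cut by ring-closing metathesis into a vinyl group on C4a (ring A) and a vinyl group on C2; O1–C2 is then cut to a ring A phenol and a ring B cinnamyl carbonate; last, the C4a–vinyl bond, the ring A hydroxyl and the C6–prenyl bond are removed.
- Enabling feature: C3–C4 of ring C lies between the aromatic carbon C4a and the benzylic, O1-bearing carbon C2, so each can carry a vinyl group and ring C can close as a 2H-chromene under neutral conditions.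
- Forward: ring A is built from resorcinol (prenyl between the two oxygens, hydroxyl para to it, then an ortho vinyl group; the symmetry of the phenol fixes the 6-prenyl pattern). Ring B is taken to a cinnamyl carbonate, the halves are joined at O1–C2, ring C closes last at C3=C4, and oxidation at C4 and deprotection follow.
- Stereochemistry: the only stereocentre, C2 (S), is set when O1–C2 is formed by iridium–phosphoramidite allylic etherification and is not touched afterwards.

Key step: step 11

Assumption: the (Sa,S,S) antipode of the phosphoramidite is taken to give the (S)-ether, as expected for simple cinnamyl carbonates and aryloxides; if this ortho-oxygenated carbonate reverses the sense, the (Ra,R,R) ligand is used and nothing else changes.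

**Route**

Step 1
Reactants: 1 resorcinol
Product: 2 1,3-bis(methoxymethoxy)benzene
Conditions: NaH (2.4 equiv), MOMCl (2.4 equiv), DMF, 0 °C to rt
Reagents that add atoms: chloromethyl methyl ether, COCCl
Why: Williamson-type O-alkylation of the bis-phenoxide by the reactive α-chloro ether is a standard acetal protection and installs the two groups that direct the metalation of step 2.

Step 2
Reactants: 2 1,3-bis(methoxymethoxy)benzene; 3 prenyl bromide (1-bromo-3-methylbut-2-ene)
Product: 5 1,3-bis(methoxymethoxy)-2-(3-methylbut-2-en-1-yl)benzene, via aryllithium 4 (not isolated)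
Conditions: n-BuLi (1.1 equiv), THF, 0 °C to rt; CuI (10 mol%), then 3, −78 °C to rt
Reagents that add atoms: none
Why: Directed ortho-metalation removes the proton flanked by both acetal oxygens, and copper-assisted SN2 alkylation of the aryl anion at the primary carbon of the allylic bromide places the prenyl group between the two oxygens with its double bond unshifted.

Step 3
Reactants: 5 1,3-bis(methoxymethoxy)-2-(3-methylbut-2-en-1-yl)benzene
Product: 7 3,5-bis(methoxymethoxy)-4-(3-methylbut-2-en-1-yl)phenol, via pinacol boronate 6 (not isolated)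
Conditions: [Ir(cod)(OMe)]2 (1.5 mol%), 4,4'-di-tert-butyl-2,2'-bipyridine (3 mol%), B2pin2 (0.6 equiv), THF, 65 °C; then aq. NaOH, 30% H2O2, 0 °C to rt
Reagents that add atoms: hydrogen peroxide, OO
Why: Iridium-catalysed aromatic C–H borylation is governed by sterics and should select the one ring C–H without an ortho substituent (para to the prenyl group), and basic peroxide oxidation of the aryl boronate (1,2-aryl shift from boron to oxygen) then gives the symmetric phenol while the trisubstituted alkene and the acetals are left alone.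

Step 4
Reactants: 7 3,5-bis(methoxymethoxy)-4-(3-methylbut-2-en-1-yl)phenol
Product: 9 6-hydroxy-2,4-bis(methoxymethoxy)-3-(3-methylbut-2-en-1-yl)benzaldehyde, via hydroxymethylphenol 8 (not isolated)
Conditions: MgCl2 (2 equiv), Et3N (4 equiv), (CH2O)n (6 equiv), MeCN, 80 °C; aq. NH4Cl work-up
Reagents that add atoms: formaldehyde (as paraformaldehyde), C=O
Why: Magnesium-mediated ortho-formylation of phenols (Casnati–Skattebøl reaction) delivers formaldehyde only ortho to the magnesium phenoxide and oxidises the resulting benzylic alcohol by hydride transfer to a second formaldehyde, and since the two ortho positions are equivalent by symmetry a single aldehyde is expected under basic conditions that spare the acetals.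

Step 5
Reactants: 9 6-hydroxy-2,4-bis(methoxymethoxy)-3-(3-methylbut-2-en-1-yl)benzaldehyde
Product: 10 2-ethenyl-3,5-bis(methoxymethoxy)-4-(3-methylbut-2-en-1-yl)phenol
Conditions: Ph3PCH3Br (3 equiv), KOt-Bu (2.9 equiv), THF, 0 °C to rt; used at once
Reagents that add atoms: methyltriphenylphosphonium bromide, C[P+](c1ccccc1)(c1ccccc1)c1ccccc1.[Br-]
Why: Wittig methylenation with an excess of the non-stabilised ylide, which tolerates the phenol as its phenoxide, should convert the aldehyde into the terminal styrene under basic conditions that keep the acetals, the prenyl group and the acid-sensitive vinylphenol intact.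

Step 6
Reactants: 11 2,4-dihydroxy-5-methoxybenzaldehyde
Product: 12 5-methoxy-2,4-bis(methoxymethoxy)benzaldehyde
Conditions: NaH (2.5 equiv), MOMCl (2.5 equiv), DMF, 0 °C to rt
Reagents that add atoms: chloromethyl methyl ether, COCCl
Why: Williamson-type O-alkylation with the α-chloro ether protects both phenols, the chelated ortho hydroxyl included once NaH has deprotonated it, as acetals that survive every later basic, reductive and organometallic step.

Step 7
Reactants: 12 5-methoxy-2,4-bis(methoxymethoxy)benzaldehyde
Product: 13 ethyl (2E)-3-[5-methoxy-2,4-bis(methoxymethoxy)phenyl]prop-2-enoate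
Conditions: (EtO)2P(O)CH2CO2Et (1.2 equiv), NaH (1.2 equiv), THF, 0 °C to rt
Reagents that add atoms: triethyl phosphonoacetate, CCOC(=O)CP(=O)(OCC)OCC
Why: Horner–Wadsworth–Emmons olefination with the stabilised phosphonate anion gives the (E)-cinnamate through the thermodynamically preferred elimination pathway.

Step 8
Reactants: 13 ethyl (2E)-3-[5-methoxy-2,4-bis(methoxymethoxy)phenyl]prop-2-enoate
Product: 14 (2E)-3-[5-methoxy-2,4-bis(methoxymethoxy)phenyl]prop-2-en-1-ol
Conditions: i-Bu2AlH (2.3 equiv), CH2Cl2, −78 °C; aq. potassium sodium tartrate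
Reagents that add atoms: none
Why: 1,2-Reduction of the conjugated ester by the electrophilic hydride i-Bu2AlH at low temperature gives the allylic alcohol without touching the alkene or the acetals.

Step 9
Reactants: 14 (2E)-3-[5-methoxy-2,4-bis(methoxymethoxy)phenyl]prop-2-en-1-ol
Product: 15 (2E)-3-[5-methoxy-2,4-bis(methoxymethoxy)phenyl]prop-2-en-1-yl methyl carbonate
Conditions: ClCO2Me (1.5 equiv), pyridine, CH2Cl2, 0 °C
Reagents that add atoms: methyl chloroformate, COC(=O)Cl
Why: Acylation of the primary alcohol with the chloroformate in the presence of pyridine gives the linear allylic carbonate, the usual leaving group for iridium-catalysed allylic substitution.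

Step 10
Reactants: 10 2-ethenyl-3,5-bis(methoxymethoxy)-4-(3-methylbut-2-en-1-yl)phenol; 15 (2E)-3-[5-methoxy-2,4-bis(methoxymethoxy)phenyl]prop-2-en-1-yl methyl carbonate
Product: 17 (S)-1-[5-methoxy-2,4-bis(methoxymethoxy)phenyl]prop-2-en-1-yl 2-ethenyl-3,5-bis(methoxymethoxy)-4-(3-methylbut-2-en-1-yl)phenyl ether, via lithium phenoxide 16 (not isolated)
Conditions: 10, n-BuLi (1.0 equiv), THF, −78 to 0 °C; then [Ir(cod)Cl]2 (2 mol%), (Sa,S,S)-(1,1'-binaphthalene-2,2'-diyl) N,N-bis[1-(2-methoxyphenyl)ethyl]phosphoramidite (4 mol%, pre-activated with n-PrNH2 at 50 °C, volatiles removed), 15 (1.2 equiv), THF, rt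
Reagents that add atoms: none
Why: Iridium-catalysed asymmetric allylic etherification: the cyclometalated iridium–phosphoramidite complex ionises the carbonate to a π-allyl complex on one face of the allyl unit and the aryloxide attacks the aryl-substituted terminus anti to the metal, so the branched ether forms and the ligand fixes C2 as (S); the ortho-methoxyphenyl ligand is chosen for the ortho-substituted cinnamyl unit, and the electron-rich aryloxide is a poor leaving group, which should slow re-ionisation of the product.

Step 11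
Reactants: 17 (S)-1-[5-methoxy-2,4-bis(methoxymethoxy)phenyl]prop-2-en-1-yl 2-ethenyl-3,5-bis(methoxymethoxy)-4-(3-methylbut-2-en-1-yl)phenyl ether
Product: 18 (2S)-2-[5-methoxy-2,4-bis(methoxymethoxy)phenyl]-5,7-bis(methoxymethoxy)-6-(3-methylbut-2-en-1-yl)-2H-chromene
Conditions: second-generation Grubbs catalyst RuCl2(=CHPh)(PCy3)(H2IMes) (5 mol%), 1,4-benzoquinone (10 mol%), CH2Cl2 (0.005 M), 40 °C, argon sparge
Reagents that add atoms: none
Why: The ruthenium benzylidene first exchanges with the less encumbered monosubstituted alkene of the allylic ether, and the new alkylidene adds to the neighbouring aryl vinyl group in a [2+2] step to a ruthenacyclobutane whose retro-[2+2] releases the C3=C4 alkene and a ruthenium methylidene, ethylene leaving the system. The closest known reaction type is ring-closing metathesis of ortho-vinylaryl allyl ethers to 2H-chromenes. Ring C (six-membered) is closed by joining the two termini of a 1,7-diene, the new double bond being endocyclic and conjugated with ring A. No stereocentre is created, and C2 is carried through because the medium is neutral and aprotic, so the doubly activated O1–C2 bond has no reason to ionise. The step needs chemoselectivity for the two vinyl groups over the prenyl alkene; this is secured by the trisubstituted nature of that alkene, which engages the catalyst slowly, and by the fact that any ring through it would be a strained meta-bridged or a large ring, while high dilution suppresses cross-metathesis and the quinone suppresses hydride-mediated alkene migration.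

Step 12
Reactants: 18 (2S)-2-[5-methoxy-2,4-bis(methoxymethoxy)phenyl]-5,7-bis(methoxymethoxy)-6-(3-methylbut-2-en-1-yl)-2H-chromene
Product: 19 (2S)-2-[5-methoxy-2,4-bis(methoxymethoxy)phenyl]-5,7-bis(methoxymethoxy)-6-(3-methylbut-2-en-1-yl)-2,3-dihydro-4H-chromen-4-one
Conditions: PdCl2 (15 mol%), CuCl (50 mol%), O2 (1 atm), DMF–H2O (7:1), rt to 40 °C
Reagents that add atoms: water, O
Why: Tsuji–Wacker oxidation: water attacks the alkene bound to divalent palladium at C4, the benzylic carbon activated by the ortho and para oxygens of ring A and remote from the inductively deactivating allylic O1, and β-hydride elimination followed by tautomerisation gives the C4 ketone, while the trisubstituted prenyl alkene is too hindered to be oxidised and C2 is not involved.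

Step 13
Reactants: 19 (2S)-2-[5-methoxy-2,4-bis(methoxymethoxy)phenyl]-5,7-bis(methoxymethoxy)-6-(3-methylbut-2-en-1-yl)-2,3-dihydro-4H-chromen-4-one
Product: 20 Kushenol V ((2S)-2-(2,4-dihydroxy-5-methoxyphenyl)-5,7-dihydroxy-6-(3-methylbut-2-en-1-yl)-2,3-dihydro-4H-chromen-4-one)
Conditions: 3 M aq. HCl–MeOH (1:5), 45 °C, short contact
Reagents that add atoms: none
Why: Acid-catalysed acetal exchange with methanol removes all four methoxymethyl groups as dimethoxymethane, a deprotection in routine use on prenylated flavanones, and the mild temperature and short contact should spare the prenyl alkene and the C2 configuration.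

**Compound list**

1 | resorcinol | Oc1cccc(O)c1 | starting material
2 | 1,3-bis(methoxymethoxy)benzene | COCOc1cccc(OCOC)c1 | intermediate
3 | prenyl bromide (1-bromo-3-methylbut-2-ene) | CC(C)=CCBr | starting material
4 | [2,6-bis(methoxymethoxy)phenyl]lithium | [Li]c1c(OCOC)cccc1OCOC | intermediate
5 | 1,3-bis(methoxymethoxy)-2-(3-methylbut-2-en-1-yl)benzene | COCOc1cccc(OCOC)c1CC=C(C)C | intermediate
6 | 2-[3,5-bis(methoxymethoxy)-4-(3-methylbut-2-en-1-yl)phenyl]-4,4,5,5-tetramethyl-1,3,2-dioxaborolane | COCOc1cc(B2OC(C)(C)C(C)(C)O2)cc(OCOC)c1CC=C(C)C | intermediate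
7 | 3,5-bis(methoxymethoxy)-4-(3-methylbut-2-en-1-yl)phenol | COCOc1cc(O)cc(OCOC)c1CC=C(C)C | intermediate
8 | 2-(hydroxymethyl)-3,5-bis(methoxymethoxy)-4-(3-methylbut-2-en-1-yl)phenol | OCc1c(O)cc(OCOC)c(CC=C(C)C)c1OCOC | intermediate
9 | 6-hydroxy-2,4-bis(methoxymethoxy)-3-(3-methylbut-2-en-1-yl)benzaldehyde | O=Cc1c(O)cc(OCOC)c(CC=C(C)C)c1OCOC | intermediate
10 | 2-ethenyl-3,5-bis(methoxymethoxy)-4-(3-methylbut-2-en-1-yl)phenol | C=Cc1c(O)cc(OCOC)c(CC=C(C)C)c1OCOC | intermediate
11 | 2,4-dihydroxy-5-methoxybenzaldehyde | COc1cc(C=O)c(O)cc1O | starting material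
12 | 5-methoxy-2,4-bis(methoxymethoxy)benzaldehyde | COc1cc(C=O)c(OCOC)cc1OCOC | intermediate
13 | ethyl (2E)-3-[5-methoxy-2,4-bis(methoxymethoxy)phenyl]prop-2-enoate | CCOC(=O)/C=C/c1cc(OC)c(OCOC)cc1OCOC | intermediate
14 | (2E)-3-[5-methoxy-2,4-bis(methoxymethoxy)phenyl]prop-2-en-1-ol | OC/C=C/c1cc(OC)c(OCOC)cc1OCOC | intermediate
15 | (2E)-3-[5-methoxy-2,4-bis(methoxymethoxy)phenyl]prop-2-en-1-yl methyl carbonate | COC(=O)OC/C=C/c1cc(OC)c(OCOC)cc1OCOC | intermediate
16 | lithium 2-ethenyl-3,5-bis(methoxymethoxy)-4-(3-methylbut-2-en-1-yl)phenolate | [Li+].[O-]c1cc(OCOC)c(CC=C(C)C)c(OCOC)c1C=C | intermediate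
17 | (S)-1-[5-methoxy-2,4-bis(methoxymethoxy)phenyl]prop-2-en-1-yl 2-ethenyl-3,5-bis(methoxymethoxy)-4-(3-methylbut-2-en-1-yl)phenyl ether | C=C[C@H](Oc1cc(OCOC)c(CC=C(C)C)c(OCOC)c1C=C)c1cc(OC)c(OCOC)cc1OCOC | intermediate
18 | (2S)-2-[5-methoxy-2,4-bis(methoxymethoxy)phenyl]-5,7-bis(methoxymethoxy)-6-(3-methylbut-2-en-1-yl)-2H-chromene | COc1cc([C@@H]2C=Cc3c(cc(OCOC)c(CC=C(C)C)c3OCOC)O2)c(OCOC)cc1OCOC | intermediate
19 | (2S)-2-[5-methoxy-2,4-bis(methoxymethoxy)phenyl]-5,7-bis(methoxymethoxy)-6-(3-methylbut-2-en-1-yl)-2,3-dihydro-4H-chromen-4-one | COc1cc([C@@H]2CC(=O)c3c(cc(OCOC)c(CC=C(C)C)c3OCOC)O2)c(OCOC)cc1OCOC | intermediate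
20 | Kushenol V, (2S)-2-(2,4-dihydroxy-5-methoxyphenyl)-5,7-dihydroxy-6-(3-methylbut-2-en-1-yl)-2,3-dihydro-4H-chromen-4-one | COc1cc([C@@H]2CC(=O)c3c(cc(O)c(CC=C(C)C)c3O)O2)c(O)cc1O | target

**Step count**

Total: 13 steps. Longest linear sequence: 9 steps (steps 1–5, then 10–13); the ring B branch (steps 6–9) joins at step 10.

**Steps most likely to fail**

1. Step 10 (allylic etherification). The aryloxide may not discriminate cleanly between the two allyl termini and the two allyl faces when the cinnamyl arene carries an ortho acetal oxygen. The catalyst can also slowly re-ionise the electron-rich branched ether, so the enantiomeric purity of 17 may drift downward. The fallback moves stereocontrol from the bond formation to a late kinetic resolution; it sets out from 10 and 15 and comes back at 19. The two fragments are coupled with the same iridium precursor and the racemic ligand to give the racemic 1-[5-methoxy-2,4-bis(methoxymethoxy)phenyl]prop-2-en-1-yl aryl ether F1. Ring-closing metathesis as in step 11 gives the racemic flavene F2, and Wacker oxidation as in step 12 gives the racemic flavanone F3. Noyori-type asymmetric transfer hydrogenation with RuCl[(R,R)-TsDPEN](p-cymene) and HCO2H–Et3N in EtOAc at rt, stopped near half conversion, is expected to reduce the (2R)-ketone to the cis-(2R,4R)-flavan-4-ol F4 and to leave the (2S)-ketone 19, which is separated by chromatography. Kinetic resolution of racemic flavanones by this reduction is established chemistry.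

2. Step 12 (Wacker oxidation). Hydroxypalladation may be slow on the cis-disubstituted ring alkene, and the C3–palladium intermediate may expel the O1 aryloxide by β-elimination and so open ring C. Long exposure may also let the acetals or the C2 centre suffer. The fallback carries the C4 oxygen into the ring closure instead of adding it afterwards; it sets out from 9 and comes back at 19. MeMgBr (excess, THF, 0 °C) adds to 9 to give the secondary benzylic alcohol F5, which MnO2 in CH2Cl2 oxidises to the ortho-hydroxyacetophenone F6. Its lithium phenoxide is etherified with 15 under the conditions of step 10 to give the (S)-ether ketone F7. KN(SiMe3)2 and t-BuMe2SiCl in THF at −78 °C convert the methyl ketone into the silyl enol ether F8. Ring-closing metathesis with the catalyst of step 11 in toluene at 60 °C closes the same C3=C4 bond and gives the 4-silyloxyflav-3-ene F9. Bu4NF buffered with AcOH in THF at 0 °C then removes silicon and protonates C3 to give 19. Ring-closing metathesis of silyl enol ethers to cyclic silyl enol ethers and their fluoride cleavage to ketones are known.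

3. Step 13 (global deprotection). Protic acid may open ring C through the ortho,para-oxygenated benzylic cation at C2, with loss of configuration. It may also add the freed 5- or 7-hydroxyl across the prenyl alkene before the last acetal has been cleaved. The fallback exchanges the acetals for silyl ethers under aprotic conditions and then hydrolyses at neutral pH; it sets out from 19 and comes back at 20. Me3SiOTf and 2,2'-bipyridyl in MeCN at 0 °C convert aromatic methoxymethyl ethers into aryl trimethylsilyl ethers, here the tetrakis(trimethylsilyl) ether F10. Addition of water at rt hydrolyses the four silyl ethers to 20 without a strong protic acid being present.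

**Further compounds**

F1 | step 10 | racemic 1-[5-methoxy-2,4-bis(methoxymethoxy)phenyl]prop-2-en-1-yl 2-ethenyl-3,5-bis(methoxymethoxy)-4-(3-methylbut-2-en-1-yl)phenyl ether | C=CC(Oc1cc(OCOC)c(CC=C(C)C)c(OCOC)c1C=C)c1cc(OC)c(OCOC)cc1OCOC
F2 | step 10 | racemic 2-[5-methoxy-2,4-bis(methoxymethoxy)phenyl]-5,7-bis(methoxymethoxy)-6-(3-methylbut-2-en-1-yl)-2H-chromene | COc1cc(C2C=Cc3c(cc(OCOC)c(CC=C(C)C)c3OCOC)O2)c(OCOC)cc1OCOC
F3 | step 10 | racemic 2-[5-methoxy-2,4-bis(methoxymethoxy)phenyl]-5,7-bis(methoxymethoxy)-6-(3-methylbut-2-en-1-yl)-2,3-dihydro-4H-chromen-4-one | COc1cc(C2CC(=O)c3c(cc(OCOC)c(CC=C(C)C)c3OCOC)O2)c(OCOC)cc1OCOC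
F4 | step 10 | (2R,4R)-2-[5-methoxy-2,4-bis(methoxymethoxy)phenyl]-5,7-bis(methoxymethoxy)-6-(3-methylbut-2-en-1-yl)-3,4-dihydro-2H-chromen-4-ol | COc1cc([C@H]2C[C@@H](O)c3c(cc(OCOC)c(CC=C(C)C)c3OCOC)O2)c(OCOC)cc1OCOC
F5 | step 12 | racemic 2-(1-hydroxyethyl)-3,5-bis(methoxymethoxy)-4-(3-methylbut-2-en-1-yl)phenol | CC(O)c1c(O)cc(OCOC)c(CC=C(C)C)c1OCOC
F6 | step 12 | 1-[6-hydroxy-2,4-bis(methoxymethoxy)-3-(3-methylbut-2-en-1-yl)phenyl]ethan-1-one | CC(=O)c1c(O)cc(OCOC)c(CC=C(C)C)c1OCOC
F7 | step 12 | (S)-1-[5-methoxy-2,4-bis(methoxymethoxy)phenyl]prop-2-en-1-yl 2-acetyl-3,5-bis(methoxymethoxy)-4-(3-methylbut-2-en-1-yl)phenyl ether | C=C[C@H](Oc1cc(OCOC)c(CC=C(C)C)c(OCOC)c1C(C)=O)c1cc(OC)c(OCOC)cc1OCOC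
F8 | step 12 | (S)-1-[5-methoxy-2,4-bis(methoxymethoxy)phenyl]prop-2-en-1-yl 2-[1-(tert-butyldimethylsilyloxy)ethenyl]-3,5-bis(methoxymethoxy)-4-(3-methylbut-2-en-1-yl)phenyl ether | C=C[C@H](Oc1cc(OCOC)c(CC=C(C)C)c(OCOC)c1C(=C)O[Si](C)(C)C(C)(C)C)c1cc(OC)c(OCOC)cc1OCOC
F9 | step 12 | (2S)-4-(tert-butyldimethylsilyloxy)-2-[5-methoxy-2,4-bis(methoxymethoxy)phenyl]-5,7-bis(methoxymethoxy)-6-(3-methylbut-2-en-1-yl)-2H-chromene | COc1cc([C@@H]2C=C(O[Si](C)(C)C(C)(C)C)c3c(cc(OCOC)c(CC=C(C)C)c3OCOC)O2)c(OCOC)cc1OCOC
F10 | step 13 | (2S)-2-[5-methoxy-2,4-bis(trimethylsilyloxy)phenyl]-6-(3-methylbut-2-en-1-yl)-5,7-bis(trimethylsilyloxy)-2,3-dihydro-4H-chromen-4-one | COc1cc([C@@H]2CC(=O)c3c(cc(O[Si](C)(C)C)c(CC=C(C)C)c3O[Si](C)(C)C)O2)c(O[Si](C)(C)C)cc1O[Si](C)(C)C
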